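With the ring numbered C1 (quaternary, bearing C7), C2 (CHOH), C3, C4 (CH2), C5 (CHOBz), C6 (CHOH), the cyclohexane is cut at C3–C4, its only edge without oxygen, so that C6, C1 and C2 with their oxygens can be taken unchanged from C2, C3 and C4 of a D-glucopyranoside. Ring-closing metathesis of an octa-1,7-diene joins former glucose C5 (ring C3) to a vinyl carbon added at glucose C1 (ring C4) and closes the six-membered carbocycle with all four stereocentres already in place. The precursor is an acyclic dienol made by zinc fragmentation of a 6-iodo-3-C-branched glucoside and vinyl addition; O2 and O6 are benzyl ethers, O1 and O7 are 2-naphthylmethyl ethers, and O5 is free.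

Key step: step 10

Remarks: NAP = 2-naphthylmethyl. Sugar intermediates carry carbohydrate numbering; carbocycles are named with the target ring numbering given above, not with lowest locants. Assumption: the commercial glucoside 1, with its (R)-benzylidene acetal (phenyl equatorial), is taken as the chiral-pool starting material. O1 and O7 are given NAP ethers so that the later double benzoylation needs no selectivity between hydroxyls.

Step 1
Reactants: 1 methyl 4,6-O-benzylidene-α-D-glucopyranoside; 2 benzyl bromide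
Product: 3 methyl 2-O-benzyl-4,6-O-benzylidene-α-D-glucopyranoside
Conditions: BnBr (1.2 equiv), Bu4NHSO4 (cat.), 5% aq. NaOH, CH2Cl2, reflux
Reagents that add atoms: benzyl bromide (2), BrCc1ccccc1
Why: Williamson etherification under phase-transfer catalysis: the 2-OH is the more acidic hydroxyl because of the adjacent anomeric acetal and should be alkylated in preference to the 3-OH; the minor 3-O-benzyl and 2,3-di-O-benzyl ethers are removed by chromatography and no stereocentre changes.

Step 2
Reactants: 3 methyl 2-O-benzyl-4,6-O-benzylidene-α-D-glucopyranoside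
Product: 4 methyl 2-O-benzyl-4,6-O-benzylidene-α-D-ribo-hexopyranosid-3-ulose
Conditions: Dess–Martin periodinane, CH2Cl2, rt
Reagents that add atoms: none
Why: Dess–Martin oxidation of the only free hydroxyl gives the 3-ketone under near-neutral conditions that should leave both acetals and the α-stereocentres C2 and C4 intact.

Step 3
Reactants: 4 methyl 2-O-benzyl-4,6-O-benzylidene-α-D-ribo-hexopyranosid-3-ulose; 5 methyltriphenylphosphonium bromide
Product: 6 methyl 2-O-benzyl-4,6-O-benzylidene-3-deoxy-3-C-methylene-α-D-ribo-hexopyranoside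
Conditions: Ph3PCH3Br, KOtBu, THF, 0 °C; then 4, –78 °C → rt
Reagents that add atoms: methyltriphenylphosphonium bromide (5, as its ylide), C[P+](c1ccccc1)(c1ccccc1)c1ccccc1.[Br-]
Why: Wittig methylenation: the small non-stabilised ylide should add to the ketone faster than it enolises it at low temperature, the trans-fused acetal ring holds C2 and C4, and no stereocentre is formed.

Step 4
Reactants: 6 methyl 2-O-benzyl-4,6-O-benzylidene-3-deoxy-3-C-methylene-α-D-ribo-hexopyranoside
Product: 7 methyl 2-O-benzyl-4,6-O-benzylidene-3-C-(hydroxymethyl)-α-D-glucopyranoside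
Conditions: OsO4 (cat.), NMO, acetone/H2O, rt
Reagents that add atoms: osmium tetroxide, O=[Os](=O)(=O)=O; N-methylmorpholine N-oxide, C[N+]1([O-])CCOCC1; water, O
Why: Catalytic syn-dihydroxylation ([3+2] addition of OsO4 with NMO as terminal oxidant) of the exocyclic alkene from the β face, because the axial anomeric methoxy group is 1,3-syn-axial to the α face of C3; the new tertiary O3 should therefore end up equatorial (gluco) with the CH2OH axial, which sets the configuration of target C1.

Step 5
Reactants: 7 methyl 2-O-benzyl-4,6-O-benzylidene-3-C-(hydroxymethyl)-α-D-glucopyranoside; 8 2-(bromomethyl)naphthalene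
Product: 9 methyl 2-O-benzyl-4,6-O-benzylidene-3-O-NAP-3-C-(NAP-oxymethyl)-α-D-glucopyranoside
Conditions: NaH, NAPBr (2.6 equiv), Bu4NI (cat.), DMF, 0 → 40 °C
Reagents that add atoms: 2-(bromomethyl)naphthalene (8), BrCc1ccc2ccccc2c1
Why: Double Williamson etherification of the primary and the tertiary alkoxide with excess halide; the two oxygens made in step 4 (later O7 and O1) thus carry an arylmethyl group that DDQ removes while benzyl ethers stay.

Step 6
Reactants: 9 methyl 2-O-benzyl-4,6-O-benzylidene-3-O-NAP-3-C-(NAP-oxymethyl)-α-D-glucopyranoside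
Product: 10 methyl 2,4-di-O-benzyl-3-O-NAP-3-C-(NAP-oxymethyl)-α-D-glucopyranoside
Conditions: BH3·THF, TMSOTf (cat.), CH2Cl2, 0 °C → rt; aqueous work-up
Reagents that add atoms: none
Why: Regioselective reductive opening of the 4,6-O-benzylidene acetal: the Lewis-acid-activated borane binds the unhindered O6, the C–O6 bond breaks and hydride reduces the oxocarbenium ion on O4, so the benzyl group should stay on O4 and the primary 6-OH is freed without touching a ring stereocentre.

Step 7
Reactants: 10 methyl 2,4-di-O-benzyl-3-O-NAP-3-C-(NAP-oxymethyl)-α-D-glucopyranoside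
Product: 11 methyl 2,4-di-O-benzyl-6-deoxy-6-iodo-3-O-NAP-3-C-(NAP-oxymethyl)-α-D-glucopyranoside
Conditions: PPh3, I2, imidazole, toluene, 70 °C
Reagents that add atoms: iodine, II
Why: Appel-type iodination: the only free hydroxyl is converted into an alkoxyphosphonium ion that iodide displaces by SN2 at the primary C6.

Step 8
Reactants: 11 methyl 2,4-di-O-benzyl-6-deoxy-6-iodo-3-O-NAP-3-C-(NAP-oxymethyl)-α-D-glucopyranoside
Product: 13 2,4-di-O-benzyl-5,6-dideoxy-3-O-NAP-3-C-(NAP-oxymethyl)-aldehydo-D-xylo-hex-5-enose, via 6-iodozincio glycoside 12 (not isolated)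
Conditions: Zn dust (activated), THF/H2O 9:1, sonication, 40 °C; crude 13 used at once
Reagents that add atoms: none
Why: Bernet–Vasella reductive fragmentation: zerovalent zinc inserts into the C6–I bond and the organozinc expels the ring oxygen, which forms the C5=C6 alkene and sets C1 free as the aldehyde after loss of methoxide; C2, C3 and C4 keep their configuration.

Step 9
Reactants: 13 2,4-di-O-benzyl-5,6-dideoxy-3-O-NAP-3-C-(NAP-oxymethyl)-aldehydo-D-xylo-hex-5-enose; 14 vinylmagnesium bromide
Product: 15 (3R,4S,5S,6R)-4,6-bis(benzyloxy)-5-(NAP-oxy)-5-(NAP-oxymethyl)octa-1,7-dien-3-ol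
Conditions: MgBr2·OEt2, CH2Cl2, –78 °C; then CH2=CHMgBr (THF solution), –78 °C; aqueous work-up
Reagents that add atoms: vinylmagnesium bromide (14), C=C[Mg]Br
Why: Grignard addition under Cram-chelate control: magnesium bridges the aldehyde oxygen and the α-benzyloxy oxygen, so the vinyl group should add anti to the quaternary carbon and give the 1,2-syn carbinol, which is the target C5 configuration; the minor epimer is removed by chromatography.

Step 10
Reactants: 15 (3R,4S,5S,6R)-4,6-bis(benzyloxy)-5-(NAP-oxy)-5-(NAP-oxymethyl)octa-1,7-dien-3-ol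
Product: 16 (1S,2R,5R,6S)-2,6-bis(benzyloxy)-1-(NAP-oxy)-1-(NAP-oxymethyl)cyclohex-3-en-5-ol
Conditions: second-generation Grubbs catalyst (H2IMes)(PCy3)Cl2Ru=CHPh (5 mol %), CH2Cl2 (0.01 M), 40 °C
Reagents that add atoms: none
Why: The ruthenium benzylidene exchanges onto the less hindered vinyl carbinol terminus, the new alkylidene undergoes intramolecular [2+2] cycloaddition with the second vinyl group, and cycloreversion of the ruthenacyclobutane forms the C3=C4 bond and a ruthenium methylidene that carries the cycle on with loss of ethene. The closest known reaction type is ring-closing metathesis of sugar-derived octa-1,7-dienols to conduritol-type cyclohexenes. The one ring formed, the six-membered carbocycle C1–C6, closes by joining the two internal alkene carbons of a 1,7-diene, which can only give the cis ring alkene. No stereocentre is formed, and C1, C2, C5 and C6 are carried through unchanged. The step needs ring closure to win over intermolecular metathesis and over ruthenium-hydride isomerisation of the allylic alcohol; high dilution, two monosubstituted alkenes, the fully substituted C1 with its flanking ethers (which favour the folded conformer) and the irreversible escape of ethene should secure this.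

Step 11
Reactants: 16 (1S,2R,5R,6S)-2,6-bis(benzyloxy)-1-(NAP-oxy)-1-(NAP-oxymethyl)cyclohex-3-en-5-ol
Product: 17 (1S,2R,5R,6S)-2,6-bis(benzyloxy)-1-(hydroxymethyl)cyclohex-3-ene-1,5-diol
Conditions: DDQ (3 equiv), CH2Cl2/pH 7 phosphate buffer 10:1, 0 °C → rt
Reagents that add atoms: none
Why: Oxidative cleavage of arylmethyl ethers by DDQ (hydride abstraction at the electron-rich naphthylmethyl CH2, then hydrolysis of the oxocarbenium ion); the benzyl ethers and the electron-poor allylic carbinol should be oxidised far more slowly, and the buffered aqueous phase intercepts the cation before a neighbouring hydroxyl can.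

Step 12
Reactants: 17 (1S,2R,5R,6S)-2,6-bis(benzyloxy)-1-(hydroxymethyl)cyclohex-3-ene-1,5-diol; 18 benzoyl chloride
Product: 19 [(1S,2R,5R,6S)-5-(benzoyloxy)-2,6-bis(benzyloxy)-1-hydroxycyclohex-3-en-1-yl]methyl benzoate
Conditions: BzCl (2.5 equiv), pyridine, DMAP (cat.), CH2Cl2, 0 °C → rt
Reagents that add atoms: benzoyl chloride (18), O=C(Cl)c1ccccc1
Why: Acylation with BzCl/pyridine under DMAP catalysis benzoylates the primary O7 and the secondary allylic O5, the only acylable hydroxyls; the tertiary O1–H, buried between three substituted carbons, should stay free, so no selectivity between hydroxyls is needed.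

Step 13
Reactants: 19 [(1S,2R,5R,6S)-5-(benzoyloxy)-2,6-bis(benzyloxy)-1-hydroxycyclohex-3-en-1-yl]methyl benzoate
Product: 20 [(1S,2R,5R,6S)-5-(benzoyloxy)-1,2,6-trihydroxycyclohexyl]methyl benzoate (CNP0264996.1)
Conditions: H2 (1 atm), Pd(OH)2/C, EtOAc/MeOH, rt
Reagents that add atoms: none
Why: Heterogeneous catalytic hydrogenation saturates the C3=C4 bond and hydrogenolyses both benzyl ethers at their benzylic C–O bonds, while the benzoates and all four stereocentres should be unaffected in the neutral medium.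

Compound list

1 | methyl 4,6-O-[(R)-benzylidene]-α-D-glucopyranoside | CO[C@@H]1[C@H](O)[C@@H](O)[C@@H]2O[C@H](c3ccccc3)OC[C@H]2O1 | starting material
2 | benzyl bromide | BrCc1ccccc1 | starting material
3 | methyl 2-O-benzyl-4,6-O-benzylidene-α-D-glucopyranoside | CO[C@@H]1[C@H](OCc3ccccc3)[C@@H](O)[C@@H]2O[C@H](c3ccccc3)OC[C@H]2O1 | intermediate
4 | methyl 2-O-benzyl-4,6-O-benzylidene-α-D-ribo-hexopyranosid-3-ulose | CO[C@@H]1[C@H](OCc3ccccc3)C(=O)[C@@H]2O[C@H](c3ccccc3)OC[C@H]2O1 | intermediate
5 | methyltriphenylphosphonium bromide | C[P+](c1ccccc1)(c1ccccc1)c1ccccc1.[Br-] | starting material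
6 | methyl 2-O-benzyl-4,6-O-benzylidene-3-deoxy-3-C-methylene-α-D-ribo-hexopyranoside | CO[C@@H]1[C@H](OCc3ccccc3)C(=C)[C@@H]2O[C@H](c3ccccc3)OC[C@H]2O1 | intermediate
7 | methyl 2-O-benzyl-4,6-O-benzylidene-3-C-(hydroxymethyl)-α-D-glucopyranoside (O3 equatorial, CH2OH axial) | CO[C@@H]1[C@H](OCc3ccccc3)[C@](O)(CO)[C@@H]2O[C@H](c3ccccc3)OC[C@H]2O1 | intermediate
8 | 2-(bromomethyl)naphthalene | BrCc1ccc2ccccc2c1 | starting material
9 | methyl 2-O-benzyl-4,6-O-benzylidene-3-O-(2-naphthylmethyl)-3-C-[(2-naphthylmethoxy)methyl]-α-D-glucopyranoside | CO[C@@H]1[C@H](OCc3ccccc3)[C@](OCc3ccc4ccccc4c3)(COCc3ccc4ccccc4c3)[C@@H]2O[C@H](c3ccccc3)OC[C@H]2O1 | intermediate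
10 | methyl 2,4-di-O-benzyl-3-O-(2-naphthylmethyl)-3-C-[(2-naphthylmethoxy)methyl]-α-D-glucopyranoside | CO[C@@H]1[C@H](OCc2ccccc2)[C@](OCc2ccc3ccccc3c2)(COCc2ccc3ccccc3c2)[C@H](OCc2ccccc2)[C@@H](CO)O1 | intermediate
11 | methyl 2,4-di-O-benzyl-6-deoxy-6-iodo-3-O-(2-naphthylmethyl)-3-C-[(2-naphthylmethoxy)methyl]-α-D-glucopyranoside | CO[C@@H]1[C@H](OCc2ccccc2)[C@](OCc2ccc3ccccc3c2)(COCc2ccc3ccccc3c2)[C@H](OCc2ccccc2)[C@@H](CI)O1 | intermediate
12 | methyl 2,4-di-O-benzyl-6-deoxy-6-(iodozincio)-3-O-(2-naphthylmethyl)-3-C-[(2-naphthylmethoxy)methyl]-α-D-glucopyranoside | CO[C@@H]1[C@H](OCc2ccccc2)[C@](OCc2ccc3ccccc3c2)(COCc2ccc3ccccc3c2)[C@H](OCc2ccccc2)[C@@H](C[Zn]I)O1 | intermediate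
13 | 2,4-di-O-benzyl-5,6-dideoxy-3-O-(2-naphthylmethyl)-3-C-[(2-naphthylmethoxy)methyl]-aldehydo-D-xylo-hex-5-enose | O=C[C@H](OCc1ccccc1)[C@](OCc1ccc2ccccc2c1)(COCc1ccc2ccccc2c1)[C@H](OCc1ccccc1)C=C | intermediate
14 | vinylmagnesium bromide | C=C[Mg]Br | starting material
15 | (3R,4S,5S,6R)-4,6-bis(benzyloxy)-5-(2-naphthylmethoxy)-5-[(2-naphthylmethoxy)methyl]octa-1,7-dien-3-ol | C=C[C@@H](O)[C@H](OCc1ccccc1)[C@](OCc1ccc2ccccc2c1)(COCc1ccc2ccccc2c1)[C@H](OCc1ccccc1)C=C | intermediate
16 | (1S,2R,5R,6S)-2,6-bis(benzyloxy)-1-(2-naphthylmethoxy)-1-[(2-naphthylmethoxy)methyl]cyclohex-3-en-5-ol (target numbering; O1 and O5 on one face, O2, O6 and C7 on the other) | O[C@@H]1C=C[C@@H](OCc2ccccc2)[C@](COCc2ccc3ccccc3c2)(OCc2ccc3ccccc3c2)[C@H]1OCc2ccccc2 | intermediate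
17 | (1S,2R,5R,6S)-2,6-bis(benzyloxy)-1-(hydroxymethyl)cyclohex-3-ene-1,5-diol (target numbering) | O[C@@H]1C=C[C@@H](OCc2ccccc2)[C@](CO)(O)[C@H]1OCc2ccccc2 | intermediate
18 | benzoyl chloride | O=C(Cl)c1ccccc1 | starting material
19 | [(1S,2R,5R,6S)-5-(benzoyloxy)-2,6-bis(benzyloxy)-1-hydroxycyclohex-3-en-1-yl]methyl benzoate (target numbering) | O=C(O[C@@H]1C=C[C@@H](OCc2ccccc2)[C@](COC(=O)c2ccccc2)(O)[C@H]1OCc2ccccc2)c3ccccc3 | intermediate
20 | [(1S,2R,5R,6S)-5-(benzoyloxy)-1,2,6-trihydroxycyclohexyl]methyl benzoate, CNP0264996.1 (target numbering) | O=C(OC[C@]1(O)[C@H](O)CC[C@@H](OC(=O)c2ccccc2)[C@@H]1O)c1ccccc1 | target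

Total step count: 13. Longest linear sequence: 13 steps (1 to 20).

Steps most likely to fail

1. Step 9: poor or reversed facial selectivity in the vinyl addition, because α-chelation, β-chelation and the open transition state compete. The fallback sets out from 13 and comes back at 19. The same addition also supplies the (3S)-epimeric dienol F1. Ring-closing metathesis under the conditions of step 10 should turn it into the 5-epi-cyclohexenol F2. A Mitsunobu reaction (PPh3, DIAD, benzoic acid, THF, 0 °C) inverts C5 and installs its benzoate in one operation to give the 5-O-benzoate F3. DDQ as in step 11 then unmasks O1 and O7 to give the diol monobenzoate F4, and benzoylation of its primary hydroxyl (BzCl 1.2 equiv, pyridine) returns to 19. Both epimers of the addition therefore converge.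

2. Step 3: enolisation of the α,α'-dialkoxy ketone by the basic ylide, leading to epimerisation at C2 or β-elimination in place of olefination. The fallback sets out from 4 and comes back at 6 by a Peterson olefination in two operations. Me3SiCH2MgCl with anhydrous CeCl3 in THF at –78 °C, a weakly basic organocerium reagent, adds to the ketone to give the β-hydroxysilane F5, whose C3 configuration is irrelevant. KH in THF then induces syn-elimination of silanolate to alkene 6.

3. Step 13: hydrogenolysis of an allylic C–O bond (C5–OBz or C2–OBn) on palladium before the alkene is saturated, which would delete an oxygen. The fallback sets out from 19 and comes back at 20. The alkene is first reduced with diimide (2-nitrobenzenesulfonyl hydrazide, Et3N, CH2Cl2, rt), which cannot cleave C–O bonds, to give the saturated dibenzoate F6. Hydrogenolysis of its two benzyl ethers (H2, Pd(OH)2/C, EtOAc) then gives 20.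

Further compounds

F1 | step 9 | (3S,4S,5S,6R)-4,6-bis(benzyloxy)-5-(2-naphthylmethoxy)-5-[(2-naphthylmethoxy)methyl]octa-1,7-dien-3-ol | C=C[C@H](O)[C@H](OCc1ccccc1)[C@](OCc1ccc2ccccc2c1)(COCc1ccc2ccccc2c1)[C@H](OCc1ccccc1)C=C
F2 | step 9 | (1S,2R,5S,6S)-2,6-bis(benzyloxy)-1-(2-naphthylmethoxy)-1-[(2-naphthylmethoxy)methyl]cyclohex-3-en-5-ol (target numbering) | O[C@H]1C=C[C@@H](OCc2ccccc2)[C@](COCc2ccc3ccccc3c2)(OCc2ccc3ccccc3c2)[C@H]1OCc2ccccc2
F3 | step 9 | (1S,2R,5R,6S)-2,6-bis(benzyloxy)-1-(2-naphthylmethoxy)-1-[(2-naphthylmethoxy)methyl]cyclohex-3-en-5-yl benzoate (target numbering) | O=C(O[C@@H]1C=C[C@@H](OCc2ccccc2)[C@](COCc2ccc3ccccc3c2)(OCc2ccc3ccccc3c2)[C@H]1OCc2ccccc2)c1ccccc1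
F4 | step 9 | (1S,2R,5R,6S)-2,6-bis(benzyloxy)-1-hydroxy-1-(hydroxymethyl)cyclohex-3-en-5-yl benzoate (target numbering) | O=C(O[C@@H]1C=C[C@@H](OCc2ccccc2)[C@](CO)(O)[C@H]1OCc2ccccc2)c1ccccc1
F5 | step 3 | methyl 2-O-benzyl-4,6-O-benzylidene-3-C-[(trimethylsilyl)methyl]-α-D-allopyranoside | CO[C@@H]1[C@H](OCc3ccccc3)[C@@](O)(C[Si](C)(C)C)[C@@H]2O[C@H](c3ccccc3)OC[C@H]2O1
F6 | step 13 | [(1S,2R,5R,6S)-5-(benzoyloxy)-2,6-bis(benzyloxy)-1-hydroxycyclohexyl]methyl benzoate (target numbering) | O=C(O[C@@H]1CC[C@@H](OCc2ccccc2)[C@](COC(=O)c2ccccc2)(O)[C@H]1OCc2ccccc2)c1ccccc1
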